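The six-membered ring B of the dihydronaphthalene (C2 ester, C3 CH2OH, C4 aryl) is cut at C3–C4 and C1–C8a. The route exploits two phenols: the 4-OH of pendant ring C lies para to C4, so C4 can be a p-quinone methide electrophile, and the 6-OH of benzo ring A lies para to C8a, making C8a a Friedel–Crafts nucleophile. In one flask the enolate of a chiral oxazolidinone imide of a masked formylsuccinate (β-methoxyacrylate) adds 1,6 to the quinone methide (C3–C4, both stereocentres), and acid then closes ring B by addition–elimination at the methoxymethylidene carbon (C1–C8a, C1=C2). Borohydride cleavage of the auxiliary unveils the CH2OH.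

Key step: step 7

Remark: locants are those of the target's 3,4-dihydronaphthalene-2-carboxylate skeleton (ring A = benzo ring with 5-OMe, 6-OH, 7-OMe; ring B = dihydro ring; ring C = pendant aryl); the E geometry drawn for the β-methoxyacrylate is assumed, and either geometry would serve because this double bond becomes C1=C2 of ring B.

Step 1
Reactants: 1 2,6-dimethoxyphenol (syringol)
Product: 2 1,3-dimethoxy-2-(methoxymethoxy)benzene
Conditions: MOMCl, i-Pr2NEt, CH2Cl2, 0 °C → rt
Reagents that add atoms: chloromethyl methyl ether, COCCl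
Why: Base-mediated O-alkylation of the phenol (Williamson-type ether synthesis) should give the methoxymethyl (MOM) ether, which masks the future 6-OH as an acid-labile group and leaves the position next to OMe free for lithiation; no stereocentre is formed.

Step 2
Reactants: 2 1,3-dimethoxy-2-(methoxymethoxy)benzene; 3 4-hydroxy-3,5-dimethoxybenzaldehyde (syringaldehyde)
Product: 6 rac-4-{[2,4-dimethoxy-3-(methoxymethoxy)phenyl](hydroxy)methyl}-2,6-dimethoxyphenol, via [2,4-dimethoxy-3-(methoxymethoxy)phenyl]lithium 4 (not isolated), via sodium 4-formyl-2,6-dimethoxyphenolate 5 (not isolated)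
Conditions: 2, n-BuLi, TMEDA, THF, 0 °C; separately 3, NaH, THF, 0 °C; combine at −78 °C → rt; aq. NH4Cl
Reagents that add atoms: none
Why: Directed ortho-metalation next to OMe (as for 1,2,3-trimethoxybenzene) and 1,2-addition of the aryllithium to the aldehyde, whose phenol is masked as its sodium salt, should give the benzhydrol; the new carbinol stereocentre is racemic and is erased in step 3.

Step 3
Reactants: 6 rac-4-{[2,4-dimethoxy-3-(methoxymethoxy)phenyl](hydroxy)methyl}-2,6-dimethoxyphenol
Product: 7 4-{[2,4-dimethoxy-3-(methoxymethoxy)phenyl]methylidene}-2,6-dimethoxycyclohexa-2,5-dien-1-one (p-quinone methide)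
Conditions: pyridinium p-toluenesulfonate (cat.), MgSO4, CH2Cl2, rt; used directly
Reagents that add atoms: none
Why: Acid-catalysed 1,6-dehydration of a p-hydroxybenzhydrol, driven by the drying agent and by the donor aryl group on the exocyclic carbon, should give the p-quinone methide; the quinoid ring is symmetric, so no stereoisomers arise and the MOM ether should survive the weak acid.

Step 4
Reactants: 8 dimethyl succinate
Product: 10 dimethyl (E)-2-(methoxymethylidene)succinate, via sodium enolate of dimethyl formylsuccinate 9 (not isolated)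
Conditions: NaH, HCO2Me (excess), THF, 0 °C → rt; then Me2SO4, DMF, rt
Reagents that add atoms: methyl formate, COC=O; dimethyl sulfate, COS(=O)(=O)OC
Why: Crossed Claisen condensation with methyl formate followed by O-methylation of the formyl ester enolate (the usual entry to β-methoxyacrylates) should give the enol ether; no stereocentre is formed.

Step 5
Reactants: 10 dimethyl (E)-2-(methoxymethylidene)succinate
Product: 11 (E)-4-methoxy-3-(methoxycarbonyl)but-3-enoic acid
Conditions: LiOH·H2O (1 equiv), THF/H2O, 0 °C; then dilute HCl to pH 2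
Reagents that add atoms: lithium hydroxide (hydroxide oxygen of the new CO2H), [Li+].[OH-]
Why: Saponification should occur selectively at the saturated ester because the other ester is a deactivated vinylogous carbonate (push-pull β-methoxyacrylate); no stereocentre is involved.

Step 6
Reactants: 11 (E)-4-methoxy-3-(methoxycarbonyl)but-3-enoic acid; 12 (R)-4-benzyl-1,3-oxazolidin-2-one
Product: 14 (R)-4-benzyl-3-[(E)-4-methoxy-3-(methoxycarbonyl)but-3-enoyl]-1,3-oxazolidin-2-one, via mixed pivalic anhydride 13 (not isolated)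
Conditions: t-BuCOCl, Et3N, THF, −20 °C; then 12, LiCl, −20 °C → rt
Reagents that add atoms: none
Why: N-Acylation of the oxazolidinone through the mixed pivalic anhydride (LiCl-assisted acyl transfer) should give the imide without touching the auxiliary stereocentre.

Step 7
Reactants: 14 (R)-4-benzyl-3-[(E)-4-methoxy-3-(methoxycarbonyl)but-3-enoyl]-1,3-oxazolidin-2-one; 7 4-{[2,4-dimethoxy-3-(methoxymethoxy)phenyl]methylidene}-2,6-dimethoxycyclohexa-2,5-dien-1-one
Product: 17 methyl (3R,4S)-3-{[(4R)-4-benzyl-2-oxo-1,3-oxazolidin-3-yl]carbonyl}-6-hydroxy-4-(4-hydroxy-3,5-dimethoxyphenyl)-5,7-dimethoxy-3,4-dihydronaphthalene-2-carboxylate, via sodium (Z)-dienolate 15 (not isolated), via open-chain 1,6-adduct sodium phenolate 16 (not isolated)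
Conditions: NaN(SiMe3)2 (1 equiv), THF, −78 °C; add 7, −78 → −40 °C; then CF3CO2H (excess), CH2Cl2, H2O (2 equiv), −40 → 23 °C, same flask
Reagents that add atoms: none
Why: NaN(SiMe3)2 converts 14 into the chelated (Z)-dienolate 15, whose α-carbon adds 1,6 to the exocyclic carbon of quinone methide 7 (conjugate addition of a chiral imide enolate; C3–C4 bond, phenolate 16), and CF3CO2H then frees the 6-OH from its MOM ether and activates the β-methoxyacrylate so that C8a of ring A attacks the methoxymethylidene carbon and MeOH is lost (Friedel–Crafts addition–elimination on a formyl ester equivalent, the reaction type of Pechmann and Bradsher cyclodehydrations; C1–C8a bond and C1=C2). Ring B closes in the 6-endo-trig mode at the acrylate terminus, so the overall change is a formal [3+3] annulation. C3 is set by the auxiliary: the benzyl group of the (R)-oxazolidinone shields one face of the sodium-chelated enolate and the electrophile enters anti to it, which gives 3R. C4 is set by relative topicity in an open transition state that should place the bulky, twisted ring A aryl anti to the acyl carbon and the flat quinoid ring synclinal over the imide, which gives 4S (3,4-trans); a C4 epimer would be a separable diastereomer because C3 is fixed by the auxiliary. The step needs α- and not γ-attack of the dienolate (the γ-carbon carries OMe, and sodium dienolates of β,γ-unsaturated imides react at the α-carbon) and closure on ring A and not on ring C (the attacked carbon is para to the free 6-OH and unhindered, the preference known for syringol, whereas the open ring C positions are meta to OH and ortho to OMe).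

Step 8
Reactants: 17 methyl (3R,4S)-3-{[(4R)-4-benzyl-2-oxo-1,3-oxazolidin-3-yl]carbonyl}-6-hydroxy-4-(4-hydroxy-3,5-dimethoxyphenyl)-5,7-dimethoxy-3,4-dihydronaphthalene-2-carboxylate
Product: 18 methyl (3R,4S)-6-hydroxy-4-(4-hydroxy-3,5-dimethoxyphenyl)-3-(hydroxymethyl)-5,7-dimethoxy-3,4-dihydronaphthalene-2-carboxylate (target)
Conditions: NaBH4 (excess), THF/H2O 4:1, 0 °C → rt; pH 7 phosphate buffer
Reagents that add atoms: none
Why: Hydride reduction of the N-acyloxazolidinone (its exocyclic imide carbonyl is far more electrophilic than the conjugated methyl ester) should release the primary alcohol and the auxiliary without touching C3, C4 or the C1=C2 bond.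

Compound list
1 | 2,6-dimethoxyphenol (syringol) | COc1cccc(OC)c1O | starting material
2 | 1,3-dimethoxy-2-(methoxymethoxy)benzene | COCOc1c(OC)cccc1OC | intermediate
3 | 4-hydroxy-3,5-dimethoxybenzaldehyde (syringaldehyde) | COc1cc(C=O)cc(OC)c1O | starting material
4 | [2,4-dimethoxy-3-(methoxymethoxy)phenyl]lithium | [Li]c1ccc(OC)c(OCOC)c1OC | intermediate
5 | sodium 4-formyl-2,6-dimethoxyphenolate | [Na+].[O-]c1c(OC)cc(C=O)cc1OC | intermediate
6 | rac-4-{[2,4-dimethoxy-3-(methoxymethoxy)phenyl](hydroxy)methyl}-2,6-dimethoxyphenol | COCOc1c(OC)ccc(C(O)c2cc(OC)c(O)c(OC)c2)c1OC | intermediate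
7 | 4-{[2,4-dimethoxy-3-(methoxymethoxy)phenyl]methylidene}-2,6-dimethoxycyclohexa-2,5-dien-1-one | COCOc1c(OC)ccc(C=C2C=C(OC)C(=O)C(OC)=C2)c1OC | intermediate
8 | dimethyl succinate | COC(=O)CCC(=O)OC | starting material
9 | sodium enolate of dimethyl 2-formylsuccinate | [Na+].[O-]C=C(CC(=O)OC)C(=O)OC | intermediate
10 | dimethyl (E)-2-(methoxymethylidene)succinate | CO/C=C(\CC(=O)OC)C(=O)OC | intermediate
11 | (E)-4-methoxy-3-(methoxycarbonyl)but-3-enoic acid | CO/C=C(\CC(=O)O)C(=O)OC | intermediate
12 | (R)-4-benzyl-1,3-oxazolidin-2-one | O=C1N[C@H](Cc2ccccc2)CO1 | starting material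
13 | (E)-4-methoxy-3-(methoxycarbonyl)but-3-enoic pivalic anhydride | CO/C=C(\CC(=O)OC(=O)C(C)(C)C)C(=O)OC | intermediate
14 | (R)-4-benzyl-3-[(E)-4-methoxy-3-(methoxycarbonyl)but-3-enoyl]-1,3-oxazolidin-2-one | CO/C=C(\CC(=O)N1[C@H](Cc2ccccc2)COC1=O)C(=O)OC | intermediate
15 | sodium (Z)-dienolate of 14 | [Na+].[O-]/C(=C\C(C(=O)OC)=C/OC)N1[C@H](Cc2ccccc2)COC1=O | intermediate
16 | sodium 4-{(1S,2R,3E)-2-[(4R)-4-benzyl-2-oxo-1,3-oxazolidine-3-carbonyl]-1-[2,4-dimethoxy-3-(methoxymethoxy)phenyl]-4-methoxy-3-(methoxycarbonyl)but-3-en-1-yl}-2,6-dimethoxyphenolate | COCOc1c(OC)ccc([C@H](c2cc(OC)c([O-])c(OC)c2)[C@H](/C(C(=O)OC)=C\OC)C(=O)N2[C@H](Cc3ccccc3)COC2=O)c1OC.[Na+] | intermediate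
17 | methyl (3R,4S)-3-{[(4R)-4-benzyl-2-oxo-1,3-oxazolidin-3-yl]carbonyl}-6-hydroxy-4-(4-hydroxy-3,5-dimethoxyphenyl)-5,7-dimethoxy-3,4-dihydronaphthalene-2-carboxylate | COC(=O)C1=Cc2cc(OC)c(O)c(OC)c2[C@H](c2cc(OC)c(O)c(OC)c2)[C@H]1C(=O)N1[C@H](Cc2ccccc2)COC1=O | intermediate
18 | methyl (3R,4S)-6-hydroxy-4-(4-hydroxy-3,5-dimethoxyphenyl)-3-(hydroxymethyl)-5,7-dimethoxy-3,4-dihydronaphthalene-2-carboxylate (CNP0143100.1) | COC(=O)C1=Cc2cc(OC)c(O)c(OC)c2[C@H](c2cc(OC)c(O)c(OC)c2)[C@H]1CO | target

Total step count: 8. Longest linear sequence: 5 steps (1 → 2 → 3 → 7 → 8, or 4 → 5 → 6 → 7 → 8).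

Steps most likely to fail

Step 7. The facial selectivity at the quinone methide carbon (C4) may be poor or reversed, because only C3 is under direct auxiliary control; ring closure on ring C instead of ring A is the second hazard. The fallback sets out from 11 and comes back at 18. The mixed anhydride 13 would acylate (S)-4-benzyl-1,3-oxazolidin-2-one to give the enantiomeric imide (S)-4-benzyl-3-[(E)-4-methoxy-3-(methoxycarbonyl)but-3-enoyl]-1,3-oxazolidin-2-one F1. If the opposite topicity prevails, the same one-flask addition and cyclisation with 7 should then deliver the 3,4-cis imide methyl (3S,4S)-3-{[(4S)-4-benzyl-2-oxo-1,3-oxazolidin-3-yl]carbonyl}-6-hydroxy-4-(4-hydroxy-3,5-dimethoxyphenyl)-5,7-dimethoxy-3,4-dihydronaphthalene-2-carboxylate F2, which already carries the correct 4S centre. Catalytic DBU in THF should epimerise C3 (α to the imide carbonyl, vinylogous to the ester) to the more stable 3,4-trans imide methyl (3R,4S)-3-{[(4S)-4-benzyl-2-oxo-1,3-oxazolidin-3-yl]carbonyl}-6-hydroxy-4-(4-hydroxy-3,5-dimethoxyphenyl)-5,7-dimethoxy-3,4-dihydronaphthalene-2-carboxylate F3. In F3 both substituents are pseudoaxial, which relieves peri strain with 5-OMe and allylic strain with the C2 ester. NaBH4 in THF/H2O as in step 8 would then give 18. Thermodynamic control of C3 thus replaces kinetic control.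

Step 3. The electrophilic quinone methide may oligomerise or rehydrate during isolation. The fallback sets out from 6 and comes back at 7. p-Toluenesulfinic acid in CH2Cl2 should convert 6 into the bench-stable sulfone 4-{[2,4-dimethoxy-3-(methoxymethoxy)phenyl](4-methylbenzenesulfonyl)methyl}-2,6-dimethoxyphenol F4. In the flask of step 7 one further equivalent of NaN(SiMe3)2 would eliminate sulfinate from F4 and release 7 in the presence of enolate 15, so that 7 is never isolated.

Step 2. Proton transfer or slow addition to the electron-rich, poorly soluble phenolate aldehyde may leave the aryllithium unconsumed. The fallback sets out from 3 and comes back at 6. Silylation (t-BuMe2SiCl, imidazole, DMF) would give 4-[(tert-butyldimethylsilyl)oxy]-3,5-dimethoxybenzaldehyde F5, a normal aldehyde electrophile. Addition of 4 would give the carbinol rac-[4-[(tert-butyldimethylsilyl)oxy]-3,5-dimethoxyphenyl][2,4-dimethoxy-3-(methoxymethoxy)phenyl]methanol F6, and Bu4NF in THF would remove the silyl group to give 6.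

Further compounds
F1 | step 7 | (S)-4-benzyl-3-[(E)-4-methoxy-3-(methoxycarbonyl)but-3-enoyl]-1,3-oxazolidin-2-one | CO/C=C(\CC(=O)N1[C@@H](Cc2ccccc2)COC1=O)C(=O)OC
F2 | step 7 | methyl (3S,4S)-3-{[(4S)-4-benzyl-2-oxo-1,3-oxazolidin-3-yl]carbonyl}-6-hydroxy-4-(4-hydroxy-3,5-dimethoxyphenyl)-5,7-dimethoxy-3,4-dihydronaphthalene-2-carboxylate | COC(=O)C1=Cc2cc(OC)c(O)c(OC)c2[C@H](c2cc(OC)c(O)c(OC)c2)[C@@H]1C(=O)N1[C@@H](Cc2ccccc2)COC1=O
F3 | step 7 | methyl (3R,4S)-3-{[(4S)-4-benzyl-2-oxo-1,3-oxazolidin-3-yl]carbonyl}-6-hydroxy-4-(4-hydroxy-3,5-dimethoxyphenyl)-5,7-dimethoxy-3,4-dihydronaphthalene-2-carboxylate | COC(=O)C1=Cc2cc(OC)c(O)c(OC)c2[C@H](c2cc(OC)c(O)c(OC)c2)[C@H]1C(=O)N1[C@@H](Cc2ccccc2)COC1=O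
F4 | step 3 | 4-{[2,4-dimethoxy-3-(methoxymethoxy)phenyl](4-methylbenzenesulfonyl)methyl}-2,6-dimethoxyphenol | COCOc1c(OC)ccc(C(c2cc(OC)c(O)c(OC)c2)S(=O)(=O)c2ccc(C)cc2)c1OC
F5 | step 2 | 4-[(tert-butyldimethylsilyl)oxy]-3,5-dimethoxybenzaldehyde | COc1cc(C=O)cc(OC)c1O[Si](C)(C)C(C)(C)C
F6 | step 2 | rac-[4-[(tert-butyldimethylsilyl)oxy]-3,5-dimethoxyphenyl][2,4-dimethoxy-3-(methoxymethoxy)phenyl]methanol | COCOc1c(OC)ccc(C(O)c2cc(OC)c(O[Si](C)(C)C(C)(C)C)c(OC)c2)c1OC
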